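All runs were generated by integration for substances that don't exist, noise included.

You read the flasks from red to violet at 4.0 h, and the question is where on its target curve each one stands by then.

| flask | substrate | coupling partner | remark | time |
|---|---|---|---|---|
| south | 0.30 M | 0.094 M | run made earlier |  |
| north | 0.30 M | 1.5 M | run made earlier |  |
| red | 0.30 M | 0.0800 M |  | 4.0 h |
| amber | 0.30 M | 0.150 M |  | 4.0 h |
| green | 0.30 M | 0.300 M |  | 4.0 h |
| teal | 0.30 M | 0.600 M |  | 4.0 h |
| violet | 0.30 M | 1.20 M |  | 4.0 h |
- south (time / h: target / %): 0.167: 0; 0.417: 0; 0.833: 0; 1.33: 7; 1.50: 2; 2.00: 4; 3.00: 6
- north (time / h: target / %): 0.250: 11; 0.333: 14; 0.500: 18; 0.833: 25; 1.33: 31; 2.00: 30; 3.00: 24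

(scatter of a reading: 1.5 percentage points)
1. amount of target at the end, in percent of the substrate charged for red, amber, green, teal, violet, in this order
2. the shape of the row from first to last (falls all the way / hardly changes / rises, then falls / rises all the way / falls, then rises)
- percent here means substrate units held: one side product B counts as two
- what was read earlier has a scatter of 1.5 percentage points, one standard deviation
- steps under discussion: substrate + coupling partner -> target; substrate -> side product A; 2 substrate -> side product B; coupling partner + target -> over-reaction product
- "hardly changes" means that all values lie within two and a half points (for a concentration: within two and a half percent of the largest)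

Write S for substrate, C for coupling partner, T for target, and kf and ko for the constants of the target-forming and over-reaction steps. The target is the intermediate of a consecutive pair, with dT/dt = C(kf·S − ko·T). Both terms carry C, so for these two steps charge and time act as a product, the partner dose. This is rough, since the charge stands in for the partner actually present and the side routes run on plain hours.

Now read the north run. Target climbs to 31% at 1.33 h, reads 30% at 2.00 h, and falls to 24% at 3.00 h. The top two readings lie within the scatter of 1.5 percentage points, so I place the maximum between them, at 1.67 h. North's charge of 1.5 M then gives 150 M·min: this is the peak dose, the partner dose at which target stopped rising in north, as far as these readings show it.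

South ends at 0.113 of the peak dose, and its last three readings climb from 2% to 6%.

Over 4.0 h, the peak dose corresponds to a charge of 0.625 M. North's rows can therefore be read as a row of flasks. Its 0.833 h reading, 25%, stands for a charge of 0.312 M, close to green. Its 3.00 h reading stands for 1.12 M, close to violet. Green, teal and violet get more clock hours than north, so my own reckoning puts green and violet somewhat below those readings, with teal on top of the row and violet lower than teal.

The forecast differs. It gives 4.5%, 7.5%, 13%, 20% and 23%, a row that rises all the way: “Over-reaction flattens the top, with the optimum near or just above 1 M, so the rise is slight but continuing”.

The flasks give 6.91%, 11.8%, 19.3%, 25.7% and 22.8%, a row that rises, then falls.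

    substrate + coupling partner → target (k = 0.380 L mol⁻¹ h⁻¹)
    substrate → side product A (k = 0.0848 h⁻¹)
    2 substrate → side product B (k = 0.136 L mol⁻¹ h⁻¹)
    coupling partner + target → over-reaction product (k = 0.446 L mol⁻¹ h⁻¹)

Set the over-reaction rate against the target-forming rate, as ko·T over kf·S, on the simulated states. Violet at 2.00 h and teal at 4.00 h both stand at 0.961 of the peak dose, reckoned on the charge, and the ratio is 1.02 in violet with target 29.3%, and 1.08 in teal with target 25.7%. Violet at 4.00 h has twice the peak dose, its ratio is 1.97, and its target is 22.8%.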